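## Retrosynthetic overview

1. Target 10 ⇐ 9 by Pd(0) removal of the only protecting group, the 4'-O-allyl ether.
2. 9 ⇐ 6 + 7 by a two-bond annulation. O1–C2 comes from phenoxide/phenacyl bromide etherification. C3–C4 comes from adding the aldehyde carbon of 7, as an acyl anion (chiral-carbene Breslow intermediate), to the aryl ketone. This sets C3 (S) on an A ring that carries no protecting group.
3. 6 ⇐ 1 by C3-prenylation, one-pot 4-O-allylation/2-O-methylation, and α-bromination through the enol silane.
4. Rings A and B are bought as aromatics (7 and 1). The pyranone ring is the only ring made, and it is made last.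

Assumption: 7 is bought as a catalogue building block, and the (5aS,10bR) triazolium salt is taken to give the 3S ketol; if a model cyclisation shows the opposite sense, its commercial antipode is used instead.

(prenyl = 3-methylbut-2-en-1-yl; allyl = prop-2-en-1-yl)

## Route

Step 1
Reactants: 1 1-(2,4-dihydroxyphenyl)ethan-1-one
Product: 2 1-[2,4-dihydroxy-3-(3-methylbut-2-en-1-yl)phenyl]ethan-1-one
Conditions: prenyl bromide (1.0 equiv), 10% aq. KOH, 0 °C → rt; chromatographic separation from the 5-prenyl and O-prenyl isomers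
Reagents that add atoms: prenyl bromide (1-bromo-3-methylbut-2-ene), CC(C)=CCBr
Why: Phenoxide C-alkylation (aqueous-base C-prenylation): in water the O-solvated resorcinolate reacts through carbon, and C3, flanked by both oxygens, is the most nucleophilic ring carbon, so a modest yield is accepted on a very cheap first step.

Step 2
Reactants: 2 1-[2,4-dihydroxy-3-(3-methylbut-2-en-1-yl)phenyl]ethan-1-one
Product: 4 1-[2-methoxy-3-(3-methylbut-2-en-1-yl)-4-(prop-2-en-1-yloxy)phenyl]ethan-1-one, via 4-O-allyl ether 3 (not isolated)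
Conditions: allyl bromide (1.0 equiv), K2CO3 (3 equiv), DMF, rt; then MeI (3 equiv), 50 °C
Reagents that add atoms: allyl bromide (3-bromoprop-1-ene), C=CCBr; iodomethane, CI
Why: Two sequential Williamson etherifications: the free 4-OH is alkylated at rt while the chelated, flanked 2-OH needs excess MeI and heat, so one pot places the allyl protecting group on O4 and the methyl on O2.

Step 3
Reactants: 4 1-[2-methoxy-3-(3-methylbut-2-en-1-yl)-4-(prop-2-en-1-yloxy)phenyl]ethan-1-one
Product: 6 2-bromo-1-[2-methoxy-3-(3-methylbut-2-en-1-yl)-4-(prop-2-en-1-yloxy)phenyl]ethan-1-one, via TMS enol ether 5 (not isolated)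
Conditions: LiHMDS (1.1 equiv), TMSCl (1.2 equiv), THF, −78 °C; then NBS (1.05 equiv), THF, −78 → 0 °C
Reagents that add atoms: N-bromosuccinimide, O=C1CCC(=O)N1Br
Why: α-Bromination of a ketone through its silyl enol ether: at −78 °C the enol silane is far more nucleophilic towards NBS than the prenyl and allyl alkenes or the arene, so only the methyl ketone is brominated.

Step 4
Reactants: 6 2-bromo-1-[2-methoxy-3-(3-methylbut-2-en-1-yl)-4-(prop-2-en-1-yloxy)phenyl]ethan-1-one; 7 2,6-dihydroxy-4-methoxybenzaldehyde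
Product: 9 (3S)-3,5-dihydroxy-7-methoxy-3-[2-methoxy-3-(3-methylbut-2-en-1-yl)-4-(prop-2-en-1-yloxy)phenyl]-2,3-dihydro-4H-chromen-4-one, via keto-aldehyde ether 8 (not isolated)
Conditions: 7 (1.3 equiv), K2CO3 (1.1 equiv), acetone, rt; filter, swap to toluene; then (5aS,10bR)-2-(pentafluorophenyl)-5a,10b-dihydro-4H,6H-indeno[2,1-b][1,2,4]triazolo[4,3-d][1,4]oxazin-2-ium tetrafluoroborate (15 mol%), Et3N (15 mol%), 4 Å MS, rt → 40 °C
Reagents that add atoms: none
Why: Proposed new method: Williamson O-phenacylation of one of the two equivalent phenols of 7 is followed, without isolation, by a chiral-NHC intramolecular crossed aldehyde–ketone benzoin reaction in which the Breslow intermediate (acyl anion at the future C4) adds 6-exo to the aryl ketone (future C3) while the indane wall of the catalyst shields one ketone face and so sets C3 as S, the free ortho-OH being expected to act as an internal proton shuttle for Breslow formation and to lock the product through a 5-OH···O=C4 hydrogen bond against retro-benzoin; the carbene is added only after the bromide is consumed because it would otherwise be alkylated, and the closest known reaction type is the enantioselective triazolium-catalysed benzoin cyclisation of isolated, O-protected 2-(2-oxo-2-arylethoxy)benzaldehydes to 3-aryl-3-hydroxychroman-4-ones.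

Step 5
Reactants: 9 (3S)-3,5-dihydroxy-7-methoxy-3-[2-methoxy-3-(3-methylbut-2-en-1-yl)-4-(prop-2-en-1-yloxy)phenyl]-2,3-dihydro-4H-chromen-4-one
Product: 10 (3S)-3,5-dihydroxy-3-[4-hydroxy-2-methoxy-3-(3-methylbut-2-en-1-yl)phenyl]-7-methoxy-2,3-dihydro-4H-chromen-4-one
Conditions: Pd(PPh3)4 (5 mol%), morpholine (5 equiv), THF, rt
Reagents that add atoms: none
Why: Tsuji–Trost-type Pd(0) deallylation: the aryl allyl ether ionises to a π-allyl complex that morpholine traps under neutral conditions, leaving the C-prenyl group, the tertiary ketol and the quaternary (non-enolisable) C3 centre untouched.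

## Compound list

1 | 1-(2,4-dihydroxyphenyl)ethan-1-one | CC(=O)c1ccc(O)cc1O | starting material
2 | 1-[2,4-dihydroxy-3-(3-methylbut-2-en-1-yl)phenyl]ethan-1-one | CC(=O)c1ccc(O)c(CC=C(C)C)c1O | intermediate
3 | 1-[2-hydroxy-3-(3-methylbut-2-en-1-yl)-4-(prop-2-en-1-yloxy)phenyl]ethan-1-one | CC(=O)c1ccc(OCC=C)c(CC=C(C)C)c1O | intermediate
4 | 1-[2-methoxy-3-(3-methylbut-2-en-1-yl)-4-(prop-2-en-1-yloxy)phenyl]ethan-1-one | CC(=O)c1ccc(OCC=C)c(CC=C(C)C)c1OC | intermediate
5 | trimethyl({1-[2-methoxy-3-(3-methylbut-2-en-1-yl)-4-(prop-2-en-1-yloxy)phenyl]ethenyl}oxy)silane | C=C(O[Si](C)(C)C)c1ccc(OCC=C)c(CC=C(C)C)c1OC | intermediate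
6 | 2-bromo-1-[2-methoxy-3-(3-methylbut-2-en-1-yl)-4-(prop-2-en-1-yloxy)phenyl]ethan-1-one | BrCC(=O)c1ccc(OCC=C)c(CC=C(C)C)c1OC | intermediate
7 | 2,6-dihydroxy-4-methoxybenzaldehyde | COc1cc(O)c(C=O)c(O)c1 | starting material
8 | 2-hydroxy-4-methoxy-6-{2-[2-methoxy-3-(3-methylbut-2-en-1-yl)-4-(prop-2-en-1-yloxy)phenyl]-2-oxoethoxy}benzaldehyde | COc1cc(O)c(C=O)c(OCC(=O)c2ccc(OCC=C)c(CC=C(C)C)c2OC)c1 | intermediate
9 | (3S)-3,5-dihydroxy-7-methoxy-3-[2-methoxy-3-(3-methylbut-2-en-1-yl)-4-(prop-2-en-1-yloxy)phenyl]-2,3-dihydro-4H-chromen-4-one | COc1cc(O)c2c(c1)OC[C@@](O)(c1ccc(OCC=C)c(CC=C(C)C)c1OC)C2=O | intermediate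
10 | (3S)-3,5-dihydroxy-3-[4-hydroxy-2-methoxy-3-(3-methylbut-2-en-1-yl)phenyl]-7-methoxy-2,3-dihydro-4H-chromen-4-one | COc1cc(O)c2c(c1)OC[C@@](O)(c1ccc(O)c(CC=C(C)C)c1OC)C2=O | target

## Step count and risks

Total steps: 5. Longest linear sequence: 5 (1 → 2 → 4 → 6 → 9 → 10); 7 enters at step 4.

Most likely to fail, step 4: the aldehyde is electron-rich, di-ortho-substituted and carries a free phenol, so carbene addition may stall or base-mediated aldol closure to a 2-aroylbenzofuran may compete. The fallback protects the phenol and runs the sequence stepwise. It sets out from 7, which is mono-allylated (allyl bromide, K2CO3, acetone, rt) to 2-hydroxy-4-methoxy-6-(prop-2-en-1-yloxy)benzaldehyde F1. F1 is alkylated with 6 (K2CO3, DMF, rt) and the product is isolated as 4-methoxy-2-{2-[2-methoxy-3-(3-methylbut-2-en-1-yl)-4-(prop-2-en-1-yloxy)phenyl]-2-oxoethoxy}-6-(prop-2-en-1-yloxy)benzaldehyde F2. F2 is cyclised with the same triazolium salt and Et3N in toluene at rt (well below the temperatures at which carbene hydroacylation of the O-allyl group occurs) to (3S)-3-hydroxy-7-methoxy-3-[2-methoxy-3-(3-methylbut-2-en-1-yl)-4-(prop-2-en-1-yloxy)phenyl]-5-(prop-2-en-1-yloxy)-2,3-dihydro-4H-chromen-4-one F3. The Pd(PPh3)4/morpholine conditions of step 5 then remove both allyl groups at once, and the fallback comes back to the route at the target 10.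

Second, step 1: direct C-prenylation gives a low yield and regioisomers. The fallback sets out from 1, which is O-allylated at the 4-OH (allyl bromide, K2CO3, acetone) to 1-[2-hydroxy-4-(prop-2-en-1-yloxy)phenyl]ethan-1-one F4. Aromatic Claisen rearrangement (N,N-diethylaniline, 200 °C), directed to C3 by the chelate-fixed ring, gives 1-[2,4-dihydroxy-3-(prop-2-en-1-yl)phenyl]ethan-1-one F5. Olefin cross-metathesis of F5 with 2-methylbut-2-ene (Grubbs second-generation catalyst, CH2Cl2, 40 °C) turns the allyl into the prenyl group and comes back to the route at 2.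

Third, step 3: electrophilic bromine may attack the prenyl group or over-brominate. The fallback avoids halogen altogether. It sets out from 4, whose potassium enolate (KHMDS, THF, −78 °C) is hydroxylated with 2-(phenylsulfonyl)-3-phenyloxaziridine (Davis reagent, inert to alkenes) to 2-hydroxy-1-[2-methoxy-3-(3-methylbut-2-en-1-yl)-4-(prop-2-en-1-yloxy)phenyl]ethan-1-one F6. Mitsunobu etherification of F6 with 7 (PPh3, DIAD, THF, 0 °C → rt) gives the keto-aldehyde ether, and the fallback comes back to the route at 8, now isolated, which enters the carbene stage of step 4.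

## Further compounds

F1 | step 4 | 2-hydroxy-4-methoxy-6-(prop-2-en-1-yloxy)benzaldehyde | COc1cc(O)c(C=O)c(OCC=C)c1
F2 | step 4 | 4-methoxy-2-{2-[2-methoxy-3-(3-methylbut-2-en-1-yl)-4-(prop-2-en-1-yloxy)phenyl]-2-oxoethoxy}-6-(prop-2-en-1-yloxy)benzaldehyde | COc1cc(OCC=C)c(C=O)c(OCC(=O)c2ccc(OCC=C)c(CC=C(C)C)c2OC)c1
F3 | step 4 | (3S)-3-hydroxy-7-methoxy-3-[2-methoxy-3-(3-methylbut-2-en-1-yl)-4-(prop-2-en-1-yloxy)phenyl]-5-(prop-2-en-1-yloxy)-2,3-dihydro-4H-chromen-4-one | COc1cc(OCC=C)c2c(c1)OC[C@@](O)(c1ccc(OCC=C)c(CC=C(C)C)c1OC)C2=O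
F4 | step 1 | 1-[2-hydroxy-4-(prop-2-en-1-yloxy)phenyl]ethan-1-one | CC(=O)c1ccc(OCC=C)cc1O
F5 | step 1 | 1-[2,4-dihydroxy-3-(prop-2-en-1-yl)phenyl]ethan-1-one | CC(=O)c1ccc(O)c(CC=C)c1O
F6 | step 3 | 2-hydroxy-1-[2-methoxy-3-(3-methylbut-2-en-1-yl)-4-(prop-2-en-1-yloxy)phenyl]ethan-1-one | OCC(=O)c1ccc(OCC=C)c(CC=C(C)C)c1OC
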